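## Retrosynthetic overview

1. C3–O bond last: catalyst-controlled allylic C–H hydroxylation of the 4(15)-exo-methylene macrocycle (key C–O bond formation, new method, sets C3).
2. C6–O bond: the angelate is introduced by invertive Mitsunobu esterification of the 6R macrocyclic alcohol (sets C6).
3. C6–C7 bond: the ten-membered ring is closed by Pd/In umpolung allylation of an aldehyde by a 3-(acetoxymethyl)butenolide, which also unveils the α-methylene lactone.
4. C8–C9 bond: asymmetric vinylogous Mukaiyama aldol of a myrcene-derived enal with 3-bromo-2-silyloxyfuran; C13 by Stille hydroxymethylation; C6 aldehyde from the diene terminus.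
5. Ring order: butenolide first (bought as 3-bromofuran-2(5H)-one), carbocycle second; starting materials are β-myrcene, 3-bromofuran-2(5H)-one and angelic acid.

Atom labels: germacrane numbering is used throughout, also for open-chain precursors. Ring carbons are C1–C10 (C1=C10 alkene, methyl C14 on C10, methylene C15 on C4); C11 (=C13H2) and C12 (C=O) sit on C7; the lactone oxygen is on C8.

Assumption: 3-bromofuran-2(5H)-one is purchased (otherwise one step from furan-2(5H)-one with Br2, then Et3N).

## Route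

Step 1
Reactants: 1 β-myrcene (7-methyl-3-methyleneocta-1,6-diene)
Product: 3 (2E)-2-methyl-6-methyleneocta-2,7-dienal (myrcenal), via (E)-myrcenol 2 (not isolated)
Conditions: SeO2 (5 mol %), t-BuOOH (2 equiv), salicylic acid (10 mol %), CH2Cl2, rt; crude alcohol then TEMPO (10 mol %), PhI(OAc)2 (1.1 equiv), CH2Cl2, rt
Reagents that add atoms: tert-butyl hydroperoxide, CC(C)(C)OO
Why: Riley-type SeO2/t-BuOOH allylic hydroxylation (ene reaction, then [2,3]-sigmatropic shift) attacks the E-methyl group of the electron-rich trisubstituted alkene with retention of the E geometry, the conjugated diene being a poorer ene partner, and the TEMPO/PhI(OAc)2 oxidation then gives the enal without touching the diene; no stereocentre is formed.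

Step 2
Reactants: 4 3-bromofuran-2(5H)-one
Product: 5 3-bromo-2-(tert-butyldimethylsilyloxy)furan
Conditions: TBSOTf (1.1 equiv), Et3N (1.3 equiv), CH2Cl2, 0 °C; distilled
Reagents that add atoms: tert-butyldimethylsilyl trifluoromethanesulfonate, CC(C)(C)[Si](C)(C)OS(=O)(=O)C(F)(F)F
Why: Soft enolisation (silyl dienol ether formation): γ-deprotonation of the butenolide by Et3N in the presence of the silyl triflate gives the aromatic 2-silyloxyfuran; no stereocentre is formed.

Step 3
Reactants: 3 myrcenal; 5 3-bromo-2-(tert-butyldimethylsilyloxy)furan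
Product: 7 (5R)-3-bromo-5-[(1S,2E)-1-hydroxy-2-methyl-6-methyleneocta-2,7-dien-1-yl]furan-2(5H)-one, via trichlorosilyl ether 6 (not isolated)
Conditions: SiCl4 (1.1 equiv), (R,R)-binaphthyldiamine-derived bisphosphoramide (5 mol %), i-Pr2NEt (10 mol %), CH2Cl2, −78 °C; aq. NaHCO3/KF work-up
Reagents that add atoms: none
Why: Lewis-base-activated SiCl4 vinylogous Mukaiyama aldol reaction: the phosphoramide-bound trichlorosilyl cation activates the enal for 1,2-addition and the silyloxyfuran attacks through its γ-carbon (C8) in an open antiperiplanar transition state that gives the anti adduct, the (R,R)-catalyst exposing the Re face of the aldehyde (9S) and thereby fixing 8R (the (S,S)-catalyst would give the antipode).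

Step 4
Reactants: 7 (5R)-3-bromo-5-[(1S,2E)-1-hydroxy-2-methyl-6-methyleneocta-2,7-dien-1-yl]furan-2(5H)-one
Product: 8 (5R)-5-[(1S,2E)-1-hydroxy-2-methyl-6-methyleneocta-2,7-dien-1-yl]-3-(hydroxymethyl)furan-2(5H)-one
Conditions: Bu3SnCH2OH (1.3 equiv), Pd2(dba)3 (2.5 mol %), AsPh3 (10 mol %), CuI (10 mol %), NMP, 50 °C
Reagents that add atoms: (tributylstannyl)methanol, CCCC[Sn](CCCC)(CCCC)CO
Why: Stille cross-coupling of the activated α-bromo-enoate (oxidative addition, CuI-assisted transfer of the hydroxymethyl group, reductive elimination) installs C13 under neutral conditions that leave the base-sensitive γ-stereocentre and the diene intact; no new stereocentre is formed.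

Step 5
Reactants: 8 (5R)-5-[(1S,2E)-1-hydroxy-2-methyl-6-methyleneocta-2,7-dien-1-yl]-3-(hydroxymethyl)furan-2(5H)-one
Product: 9 [(5R)-5-[(1S,2E)-1-acetoxy-2-methyl-6-methyleneocta-2,7-dien-1-yl]-2-oxo-2,5-dihydrofuran-3-yl]methyl acetate
Conditions: Ac2O (3 equiv), pyridine, CH2Cl2, 0 °C
Reagents that add atoms: acetic anhydride, CC(=O)OC(C)=O
Why: Pyridine-mediated O-acetylation of both hydroxyl groups at 0 °C without DMAP is faster than base-induced loss of the C9 acetate towards a γ-ylidene butenolide, giving the final C9 acetate and the activated C13 allylic acetate in one operation; no new stereocentre is formed.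

Step 6
Reactants: 9 [(5R)-5-[(1S,2E)-1-acetoxy-2-methyl-6-methyleneocta-2,7-dien-1-yl]-2-oxo-2,5-dihydrofuran-3-yl]methyl acetate
Product: 11 [(5R)-5-[(1S,2E)-1-acetoxy-8-hydroxy-2-methyl-6-methyleneoct-2-en-1-yl]-2-oxo-2,5-dihydrofuran-3-yl]methyl acetate, via dialkylborane adduct 10 (not isolated)
Conditions: disiamylborane (Sia2BH, 1.3 equiv), THF, −10 to 0 °C; then 30 % H2O2, pH 7 phosphate buffer, 0 °C
Reagents that add atoms: hydrogen peroxide, OO
Why: Brown hydroboration–oxidation: the bulky dialkylborane adds anti-Markovnikov only to the monosubstituted vinyl terminus of the 2-substituted diene (as it does for myrcene itself), leaving the 1,1-disubstituted, trisubstituted and electron-poor alkenes and the esters untouched, and buffered peroxide oxidation gives the C6 primary alcohol; no stereocentre is formed.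

Step 7
Reactants: 11 [(5R)-5-[(1S,2E)-1-acetoxy-8-hydroxy-2-methyl-6-methyleneoct-2-en-1-yl]-2-oxo-2,5-dihydrofuran-3-yl]methyl acetate
Product: 12 [(5R)-5-[(1S,2E)-1-acetoxy-2-methyl-6-methylene-8-oxooct-2-en-1-yl]-2-oxo-2,5-dihydrofuran-3-yl]methyl acetate
Conditions: Dess–Martin periodinane (1.2 equiv), NaHCO3, CH2Cl2, 0 °C; used at once
Reagents that add atoms: none
Why: Dess–Martin oxidation of the primary alcohol under buffered neutral conditions gives the β,γ-unsaturated C6 aldehyde without migration of the exo-methylene into conjugation; no stereocentre is formed.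

Step 8
Reactants: 12 [(5R)-5-[(1S,2E)-1-acetoxy-2-methyl-6-methylene-8-oxooct-2-en-1-yl]-2-oxo-2,5-dihydrofuran-3-yl]methyl acetate
Product: 14 (6R,7S,8R,9S)-9-acetoxy-6-hydroxygermacra-1(10)E,4(15),11(13)-trien-12,8-olide, via allylindium species 13 (not isolated)
Conditions: Pd(PPh3)4 (5 mol %), InI (1.5 equiv), THF, rt, slow addition of 12 (final 2 mM); pH 7 buffer quench at 0 °C
Reagents that add atoms: none
Why: Umpolung Barbier-type allylation (Tsuji–Trost ionisation of the activated primary allylic acetate by zerovalent palladium, reductive transmetalation by monovalent indium iodide, SE2′ addition through a closed six-membered chair): the C6–C7 bond forms on the butenolide face opposite the C9 substituent (trans-lactone, 7S) and the ring-locked E-type allyl unit with both tether ends equatorial gives the 6,7-anti adduct (6R), while the double bond moves to C11=C13.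

Step 9
Reactants: 14 (6R,7S,8R,9S)-9-acetoxy-6-hydroxygermacra-1(10)E,4(15),11(13)-trien-12,8-olide; 15 angelic acid ((2Z)-2-methylbut-2-enoic acid)
Product: 16 (6S,7S,8R,9S)-9-acetoxy-6-[(Z)-2-methylbut-2-enoyloxy]germacra-1(10)E,4(15),11(13)-trien-12,8-olide
Conditions: PPh3 (1.5 equiv), DIAD (1.5 equiv), toluene, 0 °C (betaine preformed), then 15 and 14, 0 °C to rt
Reagents that add atoms: none
Why: Mitsunobu esterification: the alkoxyphosphonium salt of the 6R alcohol is displaced by angelate in an SN2 reaction, so the C6–O bond is formed with inversion to give 6S, and the neutral amine-free conditions with preformed betaine avoid angelate-to-tiglate isomerisation and phosphine addition to the α-methylene lactone.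

Step 10
Reactants: 16 (6S,7S,8R,9S)-9-acetoxy-6-[(Z)-2-methylbut-2-enoyloxy]germacra-1(10)E,4(15),11(13)-trien-12,8-olide
Product: 17 (3S,6S,7S,8R,9S)-9-acetoxy-3-hydroxy-6-[(Z)-2-methylbut-2-enoyloxy]germacra-1(10)E,4(15),11(13)-trien-12,8-olide (target)
Conditions: C2-symmetric bis[2-(1-methoxyethyl)phenyl] diselenide (10 mol %, the enantiomer that furnishes 3S), t-BuOOH (2 equiv, anhydrous), 4 Å molecular sieves, CH2Cl2, 0 °C to rt, stopped before over-oxidation
Reagents that add atoms: tert-butyl hydroperoxide, CC(C)(C)OO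
Why: Proposed new method: the chiral areneseleninic acid formed in situ from the diselenide acts as an enophile on the most accessible and least deactivated alkene, the 4(15)-exo-methylene (the 1(10)-alkene is deactivated by the allylic acetate and the two enoates are electron-poor), removing a C3–H rather than a C5–H that is inductively deactivated by the C6 ester, and the resulting selenium-stereogenic allyl aryl selenoxide undergoes a [2,3]-sigmatropic shift that delivers oxygen suprafacially to one face of C3 under control of the coordinating ortho-(1-methoxyethyl) group to set 3S (the diselenide enantiomer is chosen by trial) before hydrolysis and reoxidation of selenium by t-BuOOH; the closest known reactions are the SeO2/t-BuOOH (Riley–Sharpless) allylic hydroxylation and the asymmetric [2,3]-rearrangement of chiral allyl aryl selenoxides, which have not been merged into a catalytic, stereocontrolled C–H hydroxylation.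

## Compound list

1 | β-myrcene (7-methyl-3-methyleneocta-1,6-diene) | C=CC(=C)CCC=C(C)C | starting material
2 | (2E)-2-methyl-6-methyleneocta-2,7-dien-1-ol ((E)-myrcenol) | OC/C(C)=C/CCC(=C)C=C | intermediate
3 | (2E)-2-methyl-6-methyleneocta-2,7-dienal (myrcenal) | O=C/C(C)=C/CCC(=C)C=C | intermediate
4 | 3-bromofuran-2(5H)-one | O=C1OCC=C1Br | starting material
5 | 3-bromo-2-(tert-butyldimethylsilyloxy)furan | CC(C)(C)[Si](C)(C)Oc1occc1Br | intermediate
6 | (5R)-3-bromo-5-[(1S,2E)-2-methyl-6-methylene-1-(trichlorosilyloxy)octa-2,7-dien-1-yl]furan-2(5H)-one | O=C1O[C@@H]([C@@H](O[Si](Cl)(Cl)Cl)/C(C)=C/CCC(=C)C=C)C=C1Br | intermediate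
7 | (5R)-3-bromo-5-[(1S,2E)-1-hydroxy-2-methyl-6-methyleneocta-2,7-dien-1-yl]furan-2(5H)-one | O=C1O[C@@H]([C@@H](O)/C(C)=C/CCC(=C)C=C)C=C1Br | intermediate
8 | (5R)-5-[(1S,2E)-1-hydroxy-2-methyl-6-methyleneocta-2,7-dien-1-yl]-3-(hydroxymethyl)furan-2(5H)-one | O=C1O[C@@H]([C@@H](O)/C(C)=C/CCC(=C)C=C)C=C1CO | intermediate
9 | [(5R)-5-[(1S,2E)-1-acetoxy-2-methyl-6-methyleneocta-2,7-dien-1-yl]-2-oxo-2,5-dihydrofuran-3-yl]methyl acetate | O=C1O[C@@H]([C@@H](OC(C)=O)/C(C)=C/CCC(=C)C=C)C=C1COC(C)=O | intermediate
10 | [(5R)-5-[(1S,2E)-1-acetoxy-8-[bis(3-methylbutan-2-yl)boranyl]-2-methyl-6-methyleneoct-2-en-1-yl]-2-oxo-2,5-dihydrofuran-3-yl]methyl acetate | O=C1O[C@@H]([C@@H](OC(C)=O)/C(C)=C/CCC(=C)CCB(C(C)C(C)C)C(C)C(C)C)C=C1COC(C)=O | intermediate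
11 | [(5R)-5-[(1S,2E)-1-acetoxy-8-hydroxy-2-methyl-6-methyleneoct-2-en-1-yl]-2-oxo-2,5-dihydrofuran-3-yl]methyl acetate | O=C1O[C@@H]([C@@H](OC(C)=O)/C(C)=C/CCC(=C)CCO)C=C1COC(C)=O | intermediate
12 | [(5R)-5-[(1S,2E)-1-acetoxy-2-methyl-6-methylene-8-oxooct-2-en-1-yl]-2-oxo-2,5-dihydrofuran-3-yl]methyl acetate | O=C1O[C@@H]([C@@H](OC(C)=O)/C(C)=C/CCC(=C)CC=O)C=C1COC(C)=O | intermediate
13 | {[(5R)-5-[(1S,2E)-1-acetoxy-2-methyl-6-methylene-8-oxooct-2-en-1-yl]-2-oxo-2,5-dihydrofuran-3-yl]methyl}indium acetate iodide (trivalent indium) | O=C1O[C@@H]([C@@H](OC(C)=O)/C(C)=C/CCC(=C)CC=O)C=C1C[In](I)OC(C)=O | intermediate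
14 | (6R,7S,8R,9S)-9-acetoxy-6-hydroxygermacra-1(10)E,4(15),11(13)-trien-12,8-olide | C=C1C(=O)O[C@@H]2[C@@H]1[C@H](O)CC(=C)CC/C=C(\C)[C@@H]2OC(C)=O | intermediate
15 | angelic acid ((2Z)-2-methylbut-2-enoic acid) | C/C=C(/C)C(=O)O | starting material
16 | (6S,7S,8R,9S)-9-acetoxy-6-[(Z)-2-methylbut-2-enoyloxy]germacra-1(10)E,4(15),11(13)-trien-12,8-olide | C=C1C(=O)O[C@@H]2[C@@H]1[C@@H](OC(=O)/C(C)=C\C)CC(=C)CC/C=C(\C)[C@@H]2OC(C)=O | intermediate
17 | (3S,6S,7S,8R,9S)-9-acetoxy-3-hydroxy-6-[(Z)-2-methylbut-2-enoyloxy]germacra-1(10)E,4(15),11(13)-trien-12,8-olide, i.e. (3aS,4S,7S,9E,11S,11aR)-11-acetoxy-7-hydroxy-10-methyl-3,6-dimethylidene-2-oxo-2,3,3a,4,5,6,7,8,11,11a-decahydrocyclodeca[b]furan-4-yl (2Z)-2-methylbut-2-enoate | C=C1C(=O)O[C@@H]2[C@@H]1[C@@H](OC(=O)/C(C)=C\C)CC(=C)[C@@H](O)C/C=C(\C)[C@@H]2OC(C)=O | target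

## Step count and risks

Total step count: 10 (step 1 is a telescoped two-stage oxidation). Longest linear sequence: 9 steps from β-myrcene (steps 1, 3, 4, 5, 6, 7, 8, 9, 10).

The three steps most likely to fail:

**Step 8 (macrocyclic allylation).** The risks are oligomerisation, competing ionisation of the secondary C9 allylic acetate, isomerisation of the β,γ-unsaturated aldehyde, and translactonisation of the indium alkoxide. The fallback sets out from 11 and comes back at 14. The primary allylic acetate of 11 is converted by palladium-catalysed borylation (B2pin2, Pd2(dba)3, DMSO, 50 °C) into the allylboronate alcohol F1. Dess–Martin oxidation gives the allylboronate aldehyde F2. F2 closes the ring by metal-free intramolecular allylboration (toluene, 40 °C, high dilution) through the same closed chair, so the same 7S,6R sense is expected. Mild aqueous work-up of the borate releases 14.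

**Step 9 (Mitsunobu angeloylation at the hindered C6).** The risks are elimination towards the 4(15),5-diene, participation of the lactone carbonyl (net retention), and angelate isomerisation. The fallback sets out from 14 and comes back at 16. Mitsunobu inversion with the smaller and more acidic chloroacetic acid (PPh3, DIAD, toluene) gives the (6S)-chloroacetate F3. Thiourea with NaHCO3 in EtOH removes the chloroacetyl group selectively beside the C9 acetate and gives the (6S)-alcohol F4. Retentive Yamaguchi esterification with 15 gives 16; it runs through the mixed anhydride angelic 2,4,6-trichlorobenzoic anhydride F5 (2,4,6-trichlorobenzoyl chloride, Et3N, toluene, then F4 at 75 °C without DMAP).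

**Step 10 (proposed new hydroxylation).** The risks are attack at C5 or C14, the wrong C3 epimer, and over-oxidation to the enone. The fallback uses known chemistry, sets out from 16 and comes back at 17. Catalytic SeO2 with t-BuOOH in CH2Cl2 (substrate-controlled Riley–Sharpless hydroxylation) gives 17 together with its (3R)-epimer F6. The whole mixture is oxidised with Dess–Martin periodinane to the cross-conjugated 3-oxo enone F7. Reagent-controlled 1,2-reduction with (R)-2-methyl-CBS-oxazaborolidine and catecholborane (toluene, −78 °C, alkenyl group as the large substituent) sets 3S and gives 17.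

Further compounds

F1 | step 8 | (1S,2E)-8-hydroxy-2-methyl-6-methylene-1-[(2R)-5-oxo-4-[(4,4,5,5-tetramethyl-1,3,2-dioxaborolan-2-yl)methyl]-2,5-dihydrofuran-2-yl]oct-2-en-1-yl acetate (allylboronate alcohol) | O=C1O[C@@H]([C@@H](OC(C)=O)/C(C)=C/CCC(=C)CCO)C=C1CB2OC(C)(C)C(C)(C)O2
F2 | step 8 | (1S,2E)-2-methyl-6-methylene-8-oxo-1-[(2R)-5-oxo-4-[(4,4,5,5-tetramethyl-1,3,2-dioxaborolan-2-yl)methyl]-2,5-dihydrofuran-2-yl]oct-2-en-1-yl acetate (allylboronate aldehyde) | O=C1O[C@@H]([C@@H](OC(C)=O)/C(C)=C/CCC(=C)CC=O)C=C1CB2OC(C)(C)C(C)(C)O2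
F3 | step 9 | (6S,7S,8R,9S)-9-acetoxy-6-(chloroacetoxy)germacra-1(10)E,4(15),11(13)-trien-12,8-olide | C=C1C(=O)O[C@@H]2[C@@H]1[C@@H](OC(=O)CCl)CC(=C)CC/C=C(\C)[C@@H]2OC(C)=O
F4 | step 9 | (6S,7S,8R,9S)-9-acetoxy-6-hydroxygermacra-1(10)E,4(15),11(13)-trien-12,8-olide | C=C1C(=O)O[C@@H]2[C@@H]1[C@@H](O)CC(=C)CC/C=C(\C)[C@@H]2OC(C)=O
F5 | step 9 | angelic 2,4,6-trichlorobenzoic anhydride | C/C=C(/C)C(=O)OC(=O)c1c(Cl)cc(Cl)cc1Cl
F6 | step 10 | (3R,6S,7S,8R,9S)-9-acetoxy-3-hydroxy-6-[(Z)-2-methylbut-2-enoyloxy]germacra-1(10)E,4(15),11(13)-trien-12,8-olide (3-epimer of 17) | C=C1C(=O)O[C@@H]2[C@@H]1[C@@H](OC(=O)/C(C)=C\C)CC(=C)[C@H](O)C/C=C(\C)[C@@H]2OC(C)=O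
F7 | step 10 | (6S,7S,8R,9S)-9-acetoxy-6-[(Z)-2-methylbut-2-enoyloxy]-3-oxogermacra-1(10)E,4(15),11(13)-trien-12,8-olide | C=C1C(=O)O[C@@H]2[C@@H]1[C@@H](OC(=O)/C(C)=C\C)CC(=C)C(=O)C/C=C(\C)[C@@H]2OC(C)=O
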